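**Retrosynthetic overview**

- Both aryl–CH2 bonds are cut. Each bridging CH2 carbon sits on the ring B carbon flanked by two phenolic OH groups, so it is a latent o-quinone methide, and it is bonded to C4 or C6 of the central orcinol ring (ring C). Two identical diaryl ether arms are therefore joined to one orcinol in a single twofold Friedel-Crafts step.
- Each arm is cut at the diaryl ether C–O bond. The ether carbon of ring A lies between CHO and CO2Me, so it is made by SNAr of a ring B phenoxide on a ring A aryl fluoride.
- The ring B phenol comes from orcinol (MOM protection, C2 methoxymethylation, bromination, hydroxylation). The ring A fluoride comes from 3-fluoro-5-methylphenol (bromination, MOM protection, ortho-formylation, methoxycarbonylation).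
- No ring is built: all five benzene rings are bought as arenes. The ether C–O bond is formed first, then the CH2–aryl bonds at C4 and at C6 of ring C.

Key step: step 11

Remark: the target has no stereocentre and is achiral, so nothing has to be controlled. Ring A is the ester/aldehyde ring, ring B the resorcinol ring carrying the bridge, ring C the central orcinol ring.

**Route**

Step 1
Reactants: 1 orcinol (5-methylbenzene-1,3-diol)
Product: 2 1,3-bis(methoxymethoxy)-5-methylbenzene
Conditions: NaH (2.4 equiv), DMF, 0 °C; MOMCl (2.4 equiv), 0 °C to rt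
Reagents that add atoms: chloromethyl methyl ether, COCCl
Why: Williamson-type O-alkylation of both phenoxides with a highly reactive chloromethyl ether should protect the two hydroxyls as acetals that later direct lithiation to C2.

Step 2
Reactants: 2 1,3-bis(methoxymethoxy)-5-methylbenzene
Product: 4 2-(methoxymethyl)-1,3-bis(methoxymethoxy)-5-methylbenzene, via aryllithium 3 (not isolated)
Conditions: n-BuLi (1.1 equiv), TMEDA, THF, 0 °C; MOMCl (1.3 equiv), −78 °C to rt; aq NH4Cl
Reagents that add atoms: chloromethyl methyl ether, COCCl
Why: Directed ortho-metalation should occur only at C2, the position chelated by both OMOM groups, and C-alkylation of the resulting aryllithium with the chloromethyl ether installs the benzylic methyl ether in one operation.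

Step 3
Reactants: 4 2-(methoxymethyl)-1,3-bis(methoxymethoxy)-5-methylbenzene
Product: 5 1-bromo-3-(methoxymethyl)-2,4-bis(methoxymethoxy)-6-methylbenzene
Conditions: NBS (1.0 equiv), NaHCO3, MeCN, 0 °C, dark
Reagents that add atoms: N-bromosuccinimide, O=C1CCC(=O)N1Br
Why: Electrophilic aromatic bromination has only two free positions to choose from, which are symmetry-equivalent and each ortho to one OMOM and para to the other, and the bicarbonate buffer keeps the acetals intact.

Step 4
Reactants: 5 1-bromo-3-(methoxymethyl)-2,4-bis(methoxymethoxy)-6-methylbenzene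
Product: 8 3-(methoxymethyl)-2,4-bis(methoxymethoxy)-6-methylphenol, via aryllithium 6 (not isolated), via dimethyl arylboronate 7 (not isolated)
Conditions: n-BuLi (1.05 equiv), THF, −78 °C; B(OMe)3, −78 to 0 °C; aq NaOH, 30% H2O2, 0 °C to rt
Reagents that add atoms: hydrogen peroxide, OO
Why: Bromine–lithium exchange at −78 °C is faster than any deprotonation, and borylation followed by oxidative 1,2-aryl migration from boron to oxygen under basic conditions should deliver the phenol without touching the MOM or benzylic ether groups.

Step 5
Reactants: 9 3-fluoro-5-methylphenol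
Product: 10 4-bromo-3-fluoro-5-methylphenol
Conditions: NBS (1.0 equiv), MeCN, −10 to 0 °C
Reagents that add atoms: N-bromosuccinimide, O=C1CCC(=O)N1Br
Why: Electrophilic bromination of a phenol in a polar solvent should favour the position para to OH, which is also ortho to F and to CH3, and minor ortho isomers are removed by chromatography or crystallisation.

Step 6
Reactants: 10 4-bromo-3-fluoro-5-methylphenol
Product: 11 2-bromo-1-fluoro-5-(methoxymethoxy)-3-methylbenzene
Conditions: NaH (1.2 equiv), DMF, 0 °C; MOMCl (1.2 equiv), 0 °C to rt
Reagents that add atoms: chloromethyl methyl ether, COCCl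
Why: O-alkylation of the phenoxide gives a MOM ether that survives the later base and palladium steps and, together with fluorine, directs the next metalation.

Step 7
Reactants: 11 2-bromo-1-fluoro-5-(methoxymethoxy)-3-methylbenzene
Product: 13 3-bromo-2-fluoro-6-(methoxymethoxy)-4-methylbenzaldehyde, via aryllithium 12 (not isolated)
Conditions: LiN(iPr)2 (1.1 equiv), THF, −78 °C; DMF, −78 °C; aq NH4Cl
Reagents that add atoms: N,N-dimethylformamide, CN(C)C=O
Why: Directed ortho-lithiation with a non-nucleophilic amide base should remove the ring proton flanked by F and OMOM, the most acidic site, without bromine–lithium exchange, and holding the anion at −78 °C avoids aryne formation before the formamide quench.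

Step 8
Reactants: 13 3-bromo-2-fluoro-6-(methoxymethoxy)-4-methylbenzaldehyde
Product: 14 methyl 2-fluoro-3-formyl-4-(methoxymethoxy)-6-methylbenzoate
Conditions: Pd(OAc)2 (5 mol %), Xantphos (6 mol %), CO (1–3 bar), MeOH (10 equiv), Et3N, toluene, 80 °C
Reagents that add atoms: carbon monoxide, [C-]#[O+]; methanol, CO
Why: Palladium-catalysed alkoxycarbonylation (oxidative addition of zerovalent palladium into C–Br, CO insertion, methanolysis of the acyl complex) with a wide-bite-angle ligand tolerates ortho substituents and aldehydes, and a limited amount of methanol in toluene should hold back methanolysis of the C–F bond.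

Step 9
Reactants: 8 3-(methoxymethyl)-2,4-bis(methoxymethoxy)-6-methylphenol; 14 methyl 2-fluoro-3-formyl-4-(methoxymethoxy)-6-methylbenzoate (1.1 equiv)
Product: 15 methyl 3-formyl-4-(methoxymethoxy)-2-[3-(methoxymethyl)-2,4-bis(methoxymethoxy)-6-methylphenoxy]-6-methylbenzoate
Conditions: Cs2CO3 (1.5 equiv), DMF, 25 to 60 °C
Reagents that add atoms: none
Why: Nucleophilic aromatic substitution through a Meisenheimer adduct should be fast at a fluoride with an ortho formyl and an ortho ester group, the aldehyde cannot enolise, and all acetals are stable to carbonate.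

Step 10
Reactants: 15 methyl 3-formyl-4-(methoxymethoxy)-2-[3-(methoxymethyl)-2,4-bis(methoxymethoxy)-6-methylphenoxy]-6-methylbenzoate
Product: 17 methyl 2-[2,4-dihydroxy-3-(methoxymethyl)-6-methylphenoxy]-3-formyl-4-hydroxy-6-methylbenzoate, via dimethyl acetal 16 (not isolated)
Conditions: HCl (1.25 M in MeOH), 0.02 M, 0 to 40 °C; then H2O, NaOAc buffer (pH 4–5), rt; used without chromatography
Reagents that add atoms: water, O (aldehyde oxygen returned on hydrolysis of acetal 16); methanol, CO (solvent, may exchange degenerately into the benzylic OMe)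
Why: Acid-catalysed transacetalisation to methanol should remove all three MOM groups, the benzylic methyl ether persists because any quinone methide formed from the freed ring B is re-captured by the large excess of methanol, and the mildly acidic aqueous work-up hydrolyses the aryl dimethyl acetal back to the hydrogen-bonded aldehyde.

Step 11
Reactants: 17 methyl 2-[2,4-dihydroxy-3-(methoxymethyl)-6-methylphenoxy]-3-formyl-4-hydroxy-6-methylbenzoate (2.2 equiv); 1 orcinol (1.0 equiv)
Product: 20 Praesorether G, via o-quinone methide 18 (not isolated), via mono-adduct 19 (not isolated)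
Conditions: PPTS (10 mol %), HFIP/CH2Cl2 (1:4), 25 °C; 17 added by syringe pump over several hours to 1
Reagents that add atoms: none
Why: The weak acid activates the benzylic methoxy group of 17 and the two flanking ring B hydroxyls expel methanol to give o-quinone methide 18, which orcinol attacks at the exocyclic CH2 through C4 in a conjugate Friedel-Crafts addition that rearomatises both rings; mono-adduct 19 then captures a second molecule of 18 through C6. The closest known reaction type is the acid- or heat-triggered benzylation of resorcinols and phloroglucinols by o-hydroxybenzyl alcohols and ethers, used to make methylene-bridged polyphenols. No ring closes and no stereocentre arises; two aryl–CH2 bonds join three fragments. Attack is needed at C4 and C6 of orcinol and not at C2, and this follows because C4 and C6 are ortho to one hydroxyl and para to the other, whereas C2 is only ortho to both and more crowded. Capture by orcinol must also outrun capture by the single free CH of ring B; this is favoured by the inductively withdrawing meta-aryloxy group on ring B and by the slow addition, which keeps 17 and 18 dilute. The acid is weak enough that the hydrogen-bonded, doubly flanked ring A aldehyde should not condense with the phenols.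

**Compound list**

1 | orcinol (5-methylbenzene-1,3-diol) | Cc1cc(O)cc(O)c1 | starting material
2 | 1,3-bis(methoxymethoxy)-5-methylbenzene | COCOc1cc(C)cc(OCOC)c1 | intermediate
3 | [2,6-bis(methoxymethoxy)-4-methylphenyl]lithium | [Li]c1c(OCOC)cc(C)cc1OCOC | intermediate
4 | 2-(methoxymethyl)-1,3-bis(methoxymethoxy)-5-methylbenzene | COCOc1cc(C)cc(OCOC)c1COC | intermediate
5 | 1-bromo-3-(methoxymethyl)-2,4-bis(methoxymethoxy)-6-methylbenzene | COCOc1cc(C)c(Br)c(OCOC)c1COC | intermediate
6 | [3-(methoxymethyl)-2,4-bis(methoxymethoxy)-6-methylphenyl]lithium | [Li]c1c(C)cc(OCOC)c(COC)c1OCOC | intermediate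
7 | dimethyl [3-(methoxymethyl)-2,4-bis(methoxymethoxy)-6-methylphenyl]boronate | COB(OC)c1c(C)cc(OCOC)c(COC)c1OCOC | intermediate
8 | 3-(methoxymethyl)-2,4-bis(methoxymethoxy)-6-methylphenol | COCOc1cc(C)c(O)c(OCOC)c1COC | intermediate
9 | 3-fluoro-5-methylphenol | Cc1cc(O)cc(F)c1 | starting material
10 | 4-bromo-3-fluoro-5-methylphenol | Cc1cc(O)cc(F)c1Br | intermediate
11 | 2-bromo-1-fluoro-5-(methoxymethoxy)-3-methylbenzene | COCOc1cc(C)c(Br)c(F)c1 | intermediate
12 | [3-bromo-2-fluoro-6-(methoxymethoxy)-4-methylphenyl]lithium | COCOc1cc(C)c(Br)c(F)c1[Li] | intermediate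
13 | 3-bromo-2-fluoro-6-(methoxymethoxy)-4-methylbenzaldehyde | COCOc1cc(C)c(Br)c(F)c1C=O | intermediate
14 | methyl 2-fluoro-3-formyl-4-(methoxymethoxy)-6-methylbenzoate | COCOc1cc(C)c(C(=O)OC)c(F)c1C=O | intermediate
15 | methyl 3-formyl-4-(methoxymethoxy)-2-[3-(methoxymethyl)-2,4-bis(methoxymethoxy)-6-methylphenoxy]-6-methylbenzoate | COC(=O)c1c(C)cc(OCOC)c(C=O)c1Oc1c(C)cc(OCOC)c(COC)c1OCOC | intermediate
16 | methyl 2-[2,4-dihydroxy-3-(methoxymethyl)-6-methylphenoxy]-3-(dimethoxymethyl)-4-hydroxy-6-methylbenzoate | COC(=O)c1c(C)cc(O)c(C(OC)OC)c1Oc1c(C)cc(O)c(COC)c1O | intermediate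
17 | methyl 2-[2,4-dihydroxy-3-(methoxymethyl)-6-methylphenoxy]-3-formyl-4-hydroxy-6-methylbenzoate | COC(=O)c1c(C)cc(O)c(C=O)c1Oc1c(C)cc(O)c(COC)c1O | intermediate
18 | methyl 3-formyl-4-hydroxy-2-[(4-hydroxy-2-methyl-5-methylidene-6-oxocyclohexa-1,3-dien-1-yl)oxy]-6-methylbenzoate (ring B o-quinone methide) | C=C1C(=O)C(Oc2c(C=O)c(O)cc(C)c2C(=O)OC)=C(C)C=C1O | intermediate
19 | methyl 2-{3-[(2,4-dihydroxy-6-methylphenyl)methyl]-2,4-dihydroxy-6-methylphenoxy}-3-formyl-4-hydroxy-6-methylbenzoate (mono-adduct at C4 of orcinol) | COC(=O)c1c(C)cc(O)c(C=O)c1Oc1c(C)cc(O)c(Cc2c(O)cc(O)cc2C)c1O | intermediate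
20 | Praesorether G | COC(=O)c1c(C)cc(O)c(C=O)c1Oc1c(C)cc(O)c(Cc2c(O)cc(O)c(Cc3c(O)cc(C)c(Oc4c(C=O)c(O)cc(C)c4C(=O)OC)c3O)c2C)c1O | target

**Step count**

Total: 11 steps. Longest linear sequence: 7 steps (steps 1–4, 9, 10, 11 from orcinol; equally steps 5–11 from 3-fluoro-5-methylphenol).

**Steps most likely to fail**

1. Step 11. Quinone methide 18 may be captured by the free ring B CH of 17, 19 or 20 instead of by C4/C6 of orcinol, which would lead to chain growth and over-alkylation. The fallback blocks that CH with bromine. It sets out from 15 and comes back to the route at 20. NBS (1.05 equiv, MeCN, 0 °C) should brominate the one electron-rich free position of 15, the ring B CH, to give methyl 2-[5-bromo-3-(methoxymethyl)-2,4-bis(methoxymethoxy)-6-methylphenoxy]-3-formyl-4-(methoxymethoxy)-6-methylbenzoate F1. Treatment with HCl in methanol as in step 10 should give the bromo triphenol methyl 2-[5-bromo-2,4-dihydroxy-3-(methoxymethyl)-6-methylphenoxy]-3-formyl-4-hydroxy-6-methylbenzoate F2, whose ring B has no nucleophilic CH left. Union of F2 (2.2 equiv) with orcinol under the conditions of step 11 should then give dibromo-Praesorether G F3. Palladium-catalysed hydrodebromination with formate (Pd(OAc)2, P(t-Bu)3, HCO2Na, DMF, 80–90 °C), a reduction that spares aryl aldehydes and esters, would return 20.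

2. Step 9. The hindered phenoxide of 8 may fail to reach the doubly flanked C–F carbon of 14 and instead add to the ester (acyl transfer) or decompose the substrate under prolonged basic heating. The fallback forms the ether bond before the ester is present. It sets out from 8 and 13 and comes back at 15. SNAr of the phenoxide of 8 on the fluoride of 13, activated by the ortho formyl group and flanked by bromine rather than an ester (Cs2CO3, DMF, 80–100 °C), should give 3-bromo-6-(methoxymethoxy)-2-[3-(methoxymethyl)-2,4-bis(methoxymethoxy)-6-methylphenoxy]-4-methylbenzaldehyde F4. Methoxycarbonylation of its aryl bromide (Pd(OAc)2, Xantphos, CO, MeOH, Et3N, 90 °C), now with no C–F bond open to methanolysis, would give 15.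

3. Step 8. Methanol may displace the fluoride once it is activated by two ortho carbonyl groups, and oxidative addition at the di-ortho-substituted C–Br bond may be slow. The fallback introduces the ester by a polar organometallic route. It sets out from 13 and comes back at 14. Acetalisation (HC(OMe)3, PPTS cat., MeOH, rt) should give 2-bromo-4-(dimethoxymethyl)-3-fluoro-5-(methoxymethoxy)-1-methylbenzene F5. Bromine–lithium exchange (n-BuLi, THF, −78 °C, kept cold to avoid aryne formation) and inverse addition to excess ClCO2Me should give methyl 3-(dimethoxymethyl)-2-fluoro-4-(methoxymethoxy)-6-methylbenzoate F6. Mild hydrolysis of the acetal (PPTS, acetone/H2O, rt), which leaves the aryl MOM ether alone, would give 14.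

**Further compounds**

F1 | step 11 | methyl 2-[5-bromo-3-(methoxymethyl)-2,4-bis(methoxymethoxy)-6-methylphenoxy]-3-formyl-4-(methoxymethoxy)-6-methylbenzoate | COC(=O)c1c(C)cc(OCOC)c(C=O)c1Oc1c(C)c(Br)c(OCOC)c(COC)c1OCOC
F2 | step 11 | methyl 2-[5-bromo-2,4-dihydroxy-3-(methoxymethyl)-6-methylphenoxy]-3-formyl-4-hydroxy-6-methylbenzoate | COC(=O)c1c(C)cc(O)c(C=O)c1Oc1c(C)c(Br)c(O)c(COC)c1O
F3 | step 11 | dibromo-Praesorether G (each ring B brominated at its former free CH) | COC(=O)c1c(C)cc(O)c(C=O)c1Oc1c(C)c(Br)c(O)c(Cc2c(O)cc(O)c(Cc3c(O)c(Br)c(C)c(Oc4c(C=O)c(O)cc(C)c4C(=O)OC)c3O)c2C)c1O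
F4 | step 9 | 3-bromo-6-(methoxymethoxy)-2-[3-(methoxymethyl)-2,4-bis(methoxymethoxy)-6-methylphenoxy]-4-methylbenzaldehyde | COCOc1cc(C)c(Br)c(Oc2c(C)cc(OCOC)c(COC)c2OCOC)c1C=O
F5 | step 8 | 2-bromo-4-(dimethoxymethyl)-3-fluoro-5-(methoxymethoxy)-1-methylbenzene | COCOc1cc(C)c(Br)c(F)c1C(OC)OC
F6 | step 8 | methyl 3-(dimethoxymethyl)-2-fluoro-4-(methoxymethoxy)-6-methylbenzoate | COCOc1cc(C)c(C(=O)OC)c(F)c1C(OC)OC
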